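**Retrosynthetic overview**
1. Neonambiquinone A ⇒ 2-hydroxy-3,6-bis(4-hydroxyphenyl)-1,4-benzoquinone. The last step acetylates the one vinylogous-acid OH and leaves both phenols free.
2. Hydroxyquinone ⇒ 4,7-diaryl-2,1,3-benzoxadisilol-5-ol. The two adjacent ring oxygens come from two aryl C–Si bonds (Tamao oxidation, then air).
3. Benzoxadisilole ⇒ Si–O–Si-tethered bis(arylethynyl) diyne + vinylene carbonate (a hydroxyacetylene equivalent). One decarboxylative [2+2+2] closes the central carbocycle and the five-membered oxadisilole ring together and fixes the para-terphenyl pattern.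
4. Diyne ⇒ 2 × 4-iodophenol + 1,3-diethynyl-1,1,3,3-tetramethyldisiloxane (double Sonogashira). No protecting groups are used.
5. Ring order: the outer phenol rings are bought. The central ring and the oxadisilole ring form at once, and the oxadisilole ring is excised oxidatively one step later.

Assumption: the target has no stereocentre and is achiral, so there is no enantiomer to select. The only stereocentres on the route are two transient ones in a non-isolated cycloadduct.

**Step 1**
Reactants: 1 4-iodophenol (2.1 equiv); 2 1,3-diethynyl-1,1,3,3-tetramethyldisiloxane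
Product: 4 1,3-bis[(4-hydroxyphenyl)ethynyl]-1,1,3,3-tetramethyldisiloxane, via mono-coupled ethynyl(arylethynyl)disiloxane 3 (not isolated)
Conditions: PdCl2(PPh3)2 (2 mol %), CuI (2 mol %), Et3N (4 equiv), THF, rt, Ar
Reagents that add atoms: none
Why: Double Sonogashira coupling, in which zerovalent palladium inserts into the C–I bond of 1 and each terminal C–H of 2 enters as its copper acetylide, while the C(sp)–Si and Si–O–Si bonds stay inert without fluoride or alkoxide and the free phenol is tolerated as in couplings of 4-iodophenol with trimethylsilylacetylene; no stereocentre is formed.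

**Step 2 (key step)**
Reactants: 4 1,3-bis[(4-hydroxyphenyl)ethynyl]-1,1,3,3-tetramethyldisiloxane; 5 vinylene carbonate (5 equiv)
Product: 7 4,7-bis(4-hydroxyphenyl)-1,1,3,3-tetramethyl-1,3-dihydro-2,1,3-benzoxadisilol-5-ol, via cis-fused cyclohexadiene carbonate cycloadduct 6 (not isolated)
Conditions: [Rh(cod)2]BF4 (10 mol %), rac-BINAP (10 mol %), H2 pre-activation, ClCH2CH2Cl, 80 °C, slow addition of 4
Reagents that add atoms: none
Why: Proposed new method: oxidative cyclisation of the tethered diyne on monovalent rhodium closes the oxadisilole ring and a 2,5-diaryl rhodacyclopentadiene (the tether forces C–C bond formation between the two silicon-bearing carbons, so the aryl groups end up para); suprafacial insertion of the cis-alkene 5 and reductive elimination then close the six-membered carbocycle as meso cis-adduct 6, whose two transient stereocentres vanish when C–O cleavage and loss of CO2 aromatise it to the phenol, and the symmetry of 4 allows only one regioisomer; the closest known reaction types are the cationic rhodium/BINAP decarboxylative [2+2+2] cycloaddition of 1,6-diynes with vinylene carbonate to phenols and the cobalt-catalysed [2+2+2] cyclisation of Si–CH2–Si-tethered diethynylsilanes to 1,3-disilaindanes.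

**Step 3**
Reactants: 7 4,7-bis(4-hydroxyphenyl)-1,1,3,3-tetramethyl-1,3-dihydro-2,1,3-benzoxadisilol-5-ol
Product: 9 2-hydroxy-3,6-bis(4-hydroxyphenyl)-1,4-benzoquinone, via 3,6-bis(4-hydroxyphenyl)benzene-1,2,4-triol 8 (not isolated)
Conditions: 30% aq H2O2 (2.2 equiv), KF, KHCO3, THF/MeOH, 0 °C to rt, Ar; then air, rt; 1 M HCl work-up
Reagents that add atoms: hydrogen peroxide, OO
Why: Tamao–Kumada oxidation, in which fluoride and hydroperoxide add to the oxygen-activated silicon atoms and each electron-rich aryl carbon migrates from Si to O at the same ring position, solvolysis frees 8, and its hydroxyhydroquinone core autoxidises in air at about pH 8 to the para-quinone, which sits in the medium as its poorly electrophilic anion and so survives the small peroxide excess; no stereocentre is formed.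

**Step 4**
Reactants: 9 2-hydroxy-3,6-bis(4-hydroxyphenyl)-1,4-benzoquinone
Product: 11 neonambiquinone A [2-acetoxy-3,6-bis(4-hydroxyphenyl)-1,4-benzoquinone], via diisopropylethylammonium quinonolate 10 (not isolated)
Conditions: i-Pr2NEt (1.0 equiv), THF, −78 °C; AcCl (1.0 equiv), −78 to −30 °C; pH 4 buffer quench
Reagents that add atoms: acetyl chloride, CC(=O)Cl
Why: Chemoselective O-acylation, in which only the hydroxyquinone OH (pKa about 4–5 against about 10 for the phenols) is deprotonated by one equivalent of hindered amine, anion 10 is the only good nucleophile for AcCl at low temperature, no free base remains afterwards to shuttle the acetyl group to the phenols, and acylation at O-2 gives the more stable para-quinone; no stereocentre is formed.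

**Compound list**
1 | 4-iodophenol | Oc1ccc(I)cc1 | starting material
2 | 1,3-diethynyl-1,1,3,3-tetramethyldisiloxane | C#C[Si](C)(C)O[Si](C)(C)C#C | starting material
3 | 1-ethynyl-3-[(4-hydroxyphenyl)ethynyl]-1,1,3,3-tetramethyldisiloxane (not isolated) | C#C[Si](C)(C)O[Si](C)(C)C#Cc1ccc(O)cc1 | intermediate
4 | 1,3-bis[(4-hydroxyphenyl)ethynyl]-1,1,3,3-tetramethyldisiloxane | Oc1ccc(cc1)C#C[Si](C)(C)O[Si](C)(C)C#Cc1ccc(O)cc1 | intermediate
5 | vinylene carbonate (1,3-dioxol-2-one) | O=C1OC=CO1 | starting material
6 | meso cis-fused cyclohexa-1,3-diene carbonate: oxadisilole-fused diene with aryl groups on the diene termini and a cyclic carbonate on the two sp3 CH carbons (not isolated) | C[Si]1(C)O[Si](C)(C)C2=C(c3ccc(O)cc3)[C@H]3OC(=O)O[C@H]3C(c3ccc(O)cc3)=C12 | intermediate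
7 | 4,7-bis(4-hydroxyphenyl)-1,1,3,3-tetramethyl-1,3-dihydro-2,1,3-benzoxadisilol-5-ol | C[Si]1(C)O[Si](C)(C)c2c1c(-c1ccc(O)cc1)cc(O)c2-c1ccc(O)cc1 | intermediate
8 | 3,6-bis(4-hydroxyphenyl)benzene-1,2,4-triol (not isolated) | Oc1ccc(cc1)-c1cc(O)c(-c2ccc(O)cc2)c(O)c1O | intermediate
9 | 2-hydroxy-3,6-bis(4-hydroxyphenyl)-1,4-benzoquinone | Oc1ccc(cc1)C1=CC(=O)C(c2ccc(O)cc2)=C(O)C1=O | intermediate
10 | N,N-diisopropylethylammonium salt of 9, deprotonated at the quinone OH (not isolated) | CC[NH+](C(C)C)C(C)C.[O-]C1=C(c2ccc(O)cc2)C(=O)C=C(c2ccc(O)cc2)C1=O | intermediate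
11 | neonambiquinone A, 2-acetoxy-3,6-bis(4-hydroxyphenyl)-1,4-benzoquinone (achiral) | CC(=O)OC1=C(c2ccc(O)cc2)C(=O)C=C(c2ccc(O)cc2)C1=O | target

**Totals**
Total step count: 4. Longest linear sequence: 4.

**Steps most likely to fail, and fallbacks**

**Step 2.** The hindered 2,5-diaryl rhodacycle has to insert a weakly binding alkene, silicon is forced into the ring positions remote from the metal, and 4 may oligomerise instead.

The fallback sets out from 4 and replaces the decarboxylative alkene cycloaddition by an all-alkyne cyclotrimerisation in which boron stands in for the missing oxygen.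
- 4 and ethynylboronic acid pinacol ester (C#CB1OC(C)(C)C(C)(C)O1, slow addition) are heated with CpCo(CO)2 (15 mol %) in refluxing xylene under irradiation.
- This gives the arylboronate 4,7-bis(4-hydroxyphenyl)-1,1,3,3-tetramethyl-5-(4,4,5,5-tetramethyl-1,3,2-dioxaborolan-2-yl)-1,3-dihydro-2,1,3-benzoxadisilole F1.
- The peroxide medium of step 3, with one more equivalent of H2O2, oxidises the C–B bond and both C–Si bonds at once. The route is rejoined at 8, which goes on to 9 in air.

**Step 3.** Two crowded aryl–Si bonds must both be oxidised, and the hydroxyquinone can be cleaved or ring-contracted by alkaline peroxide.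

The fallback sets out from 7, uses silicon only as a traceless tether, and brings in the oxygens by quinone chemistry.
- TBAF in wet THF at 60 °C strips both silicon atoms to give 2,5-bis(4-hydroxyphenyl)phenol F2.
- Co(salen) and O2 in DMF oxidise the only phenol with a free para position to 2,5-bis(4-hydroxyphenyl)-1,4-benzoquinone F3.
- Thiele–Winter acetoxylation (Ac2O, cat. H2SO4, rt to 40 °C) adds acetate to one of the two equivalent quinone CH positions and acetylates every OH. The product is 3,6-bis(4-acetoxyphenyl)benzene-1,2,4-triyl triacetate F4.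
- K2CO3 in MeOH under air removes all five acetates. The route comes back through 8 to 9.

**Step 4.** The acetoxyquinone is itself an acyl donor, so the acetyl group may drift to the phenols. The quinonolate is also ambident.

The fallback sets out from 9 and gives up the protecting-group-free finish.
- TBSCl (3.5 equiv) and imidazole in DMF give 2-(tert-butyldimethylsilyloxy)-3,6-bis[4-(tert-butyldimethylsilyloxy)phenyl]-1,4-benzoquinone F5.
- Brief stirring in MeOH with a trace of AcOH removes only the vinylogous silyl ester, giving 2-hydroxy-3,6-bis[4-(tert-butyldimethylsilyloxy)phenyl]-1,4-benzoquinone F6.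
- Ac2O and pyridine in CH2Cl2 at 0 °C acetylate the single free OH to give 2-acetoxy-3,6-bis[4-(tert-butyldimethylsilyloxy)phenyl]-1,4-benzoquinone F7.
- Et3N·3HF in MeCN at 0 °C, which is mildly acidic with no free base, removes the two aryl silyl ethers. The route comes back at 11.

**Further compounds**
F1 | step 2 | 4,7-bis(4-hydroxyphenyl)-1,1,3,3-tetramethyl-5-(4,4,5,5-tetramethyl-1,3,2-dioxaborolan-2-yl)-1,3-dihydro-2,1,3-benzoxadisilole | C[Si]1(C)O[Si](C)(C)c2c1c(-c1ccc(O)cc1)cc(B1OC(C)(C)C(C)(C)O1)c2-c1ccc(O)cc1
F2 | step 3 | 2,5-bis(4-hydroxyphenyl)phenol | Oc1ccc(cc1)-c1ccc(-c2ccc(O)cc2)c(O)c1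
F3 | step 3 | 2,5-bis(4-hydroxyphenyl)-1,4-benzoquinone | Oc1ccc(cc1)C1=CC(=O)C(=CC1=O)c1ccc(O)cc1
F4 | step 3 | 3,6-bis(4-acetoxyphenyl)benzene-1,2,4-triyl triacetate | CC(=O)Oc1ccc(cc1)-c1cc(OC(C)=O)c(-c2ccc(OC(C)=O)cc2)c(OC(C)=O)c1OC(C)=O
F5 | step 4 | 2-(tert-butyldimethylsilyloxy)-3,6-bis[4-(tert-butyldimethylsilyloxy)phenyl]-1,4-benzoquinone | CC(C)(C)[Si](C)(C)Oc1ccc(cc1)C1=CC(=O)C(c2ccc(O[Si](C)(C)C(C)(C)C)cc2)=C(O[Si](C)(C)C(C)(C)C)C1=O
F6 | step 4 | 2-hydroxy-3,6-bis[4-(tert-butyldimethylsilyloxy)phenyl]-1,4-benzoquinone | CC(C)(C)[Si](C)(C)Oc1ccc(cc1)C1=CC(=O)C(c2ccc(O[Si](C)(C)C(C)(C)C)cc2)=C(O)C1=O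
F7 | step 4 | 2-acetoxy-3,6-bis[4-(tert-butyldimethylsilyloxy)phenyl]-1,4-benzoquinone | CC(=O)OC1=C(c2ccc(O[Si](C)(C)C(C)(C)C)cc2)C(=O)C=C(c2ccc(O[Si](C)(C)C(C)(C)C)cc2)C1=O
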